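Vitisinol B is disconnected at the O–C2 bond of the dihydrofuran fused to ring A. Furan C2 carries a 4-hydroxyphenyl group and the oxygen on C6 of ring A, so it is a latent p-quinone methide carbon and the target is a cycloisomer of an open 5-(4-hydroxybenzylidene)dibenzosuberane. In one operation, acid puts a proton on ring carbon C5 and the peri C6 phenol on the benzylic carbon; this closes the furan, forms the C–O bond and sets both furan stereocentres. The precursor is the fully deprotected heptaphenol aldehyde that already holds the trans-10,11-diaryl centres in absolute form, built by two Friedel–Crafts acylations, α-arylation, transfer hydrogenation with dynamic resolution and a diastereoselective arylation.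

Key step: step 10

Remark: locants are those of dibenzo[a,d][7]annulene and are kept throughout (C5 bridging carbon; ring A = C5a–C9a, bearing C10 and the C6/C8 oxygens; ring B = C11a–C4a, bearing C11 and the C1/C3 oxygens; Cα = benzylidene carbon, later furan C2); the benzylidene compounds are assumed to form as E/Z mixtures, drawn E, which converge in step 10 because the cation rotates freely.

Step 1
Reactants: 1 methyl 3,5-dimethoxyphenylacetate; 2 3,5-dimethoxybenzoyl chloride
Product: 3 ring-A keto ester (2-aroyl arylacetate)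
Conditions: SnCl4 (1.5 equiv), CH2Cl2, 0 °C → rt
Reagents that add atoms: none
Why: Friedel–Crafts acylation, in which the aroyl cation from 2 should attack C2 of 1 (para to one methoxy, ortho to the other, less hindered than C4), while 2 cannot acylate itself because its own ring carries the deactivating acyl chloride and SnCl4 is mild enough to spare the peri methyl ether.

Step 2
Reactants: 3 ring-A keto ester
Product: 4 keto acid
Conditions: LiOH·H2O, THF/H2O, rt; then 1 M HCl
Reagents that add atoms: lithium hydroxide, [Li+].[OH-]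
Why: Ester saponification (BAc2), to which the non-enolisable diaryl ketone and the aryl ethers are inert.

Step 3
Reactants: 4 keto acid
Product: 5 tricyclic 5,11-diketone
Conditions: Eaton's reagent (P2O5 in MeSO3H), 60 °C
Reagents that add atoms: none
Why: Intramolecular Friedel–Crafts acylation closing the seven-membered ring, in which the arylacetyl cation attacks C2 of the 3,5-dimethoxybenzoyl ring (ortho/para to its two methoxy groups, which are not conjugated with the ketone and keep this ring the more nucleophilic one), in analogy to the strong-acid closure of 2-aroylbenzoic acids to anthraquinones, the two ortho positions being equivalent.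

Step 4
Reactants: 5 tricyclic 5,11-diketone; 6 4-bromo-2-iodoanisole
Product: 7 racemic 10-aryl diketone
Conditions: Pd2(dba)3 (2.5 mol %), Xantphos (6 mol %), K3PO4, toluene, 80 °C
Reagents that add atoms: none
Why: Pd-catalysed ketone α-arylation (Buchwald–Hartwig type), in which only C10 is enolisable, the benzylic enolate couples at the C–I bond (oxidative addition far faster than at C–Br) and the product rests as its hindered enolate so that a second arylation should not follow; the new C10 centre is racemic and labile.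

Step 5
Reactants: 7 racemic 10-aryl diketone
Product: 8 cis-(10R,11S) hydroxy ketone
Conditions: RuCl[(S,S)-TsDPEN](p-cymene) (2 mol %), HCO2H/Et3N (5:2), DMF, 40 °C
Reagents that add atoms: none
Why: Noyori-type asymmetric transfer hydrogenation with dynamic kinetic resolution, in which Et3N racemises C10 through the enol, the hindered diaryl ketone C5 should stay untouched, and the (S,S)-catalyst is expected to reduce the aryl alkyl ketone C11 of the matched enantiomer anti to the C10 aryl, giving the cis (10R,11S) carbinol in the sense in which 1-tetralone gives (S)-1-tetralol (to be confirmed; the (R,R)-catalyst is the remedy).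

Step 6
Reactants: 8 cis-(10R,11S) hydroxy ketone; 9 anisole
Product: 10 trans-(10R,11S) diaryl ketone
Conditions: TfOH (10 mol %), anisole (20 equiv), HFIP/CH2Cl2, −20 → 0 °C
Reagents that add atoms: none
Why: SN1 Friedel–Crafts alkylation, in which 8 (also if it rests as its O11–C5 hemiketal tautomer) ionises to a C11 cation stabilised by the ortho and para methoxy groups of ring B and anisole attacks through its para carbon on the face anti to the C10 aryl, setting C11 (S) trans to the untouched C10 centre, while HFIP and excess arene favour capture over E1 loss of H10.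

Step 7
Reactants: 10 trans-(10R,11S) diaryl ketone; 11 4-methoxybenzylmagnesium chloride
Product: 13 bromo benzylidene heptamethyl ether, via C5 tertiary carbinol 12 (not isolated)
Conditions: 11 (3 equiv), THF, 0 °C → rt; H2O work-up; then TsOH·H2O (5 mol %), toluene, 40 °C
Reagents that add atoms: none
Why: Grignard 1,2-addition to the non-enolisable diaryl ketone (as in additions to dibenzosuberone) followed by E1 dehydration, in which the bis-benzylic C5 cation can lose a proton only from the anisyl CH2; the C5 centre of 12 is transient and the alkene geometry is immaterial.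

Step 8
Reactants: 13 bromo benzylidene heptamethyl ether
Product: 15 heptamethyl ether aldehyde, via aryllithium 14 (not isolated)
Conditions: n-BuLi (1.1 equiv), THF, −78 °C; DMF, −78 → 0 °C; H2O
Reagents that add atoms: N,N-dimethylformamide, CN(C)C=O
Why: Bromine–lithium exchange, which at −78 °C should outrun benzylic deprotonation and addition to the stilbene, followed by Bouveault formylation of the aryllithium with DMF.

Step 9
Reactants: 15 heptamethyl ether aldehyde
Product: 16 seco-vitisinol B
Conditions: BBr3 (12 equiv), CH2Cl2, −78 → 0 °C; ice/water quench, immediate EtOAc extraction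
Reagents that add atoms: none
Why: Lewis-acid cleavage of aryl methyl ethers (bromide attacks the methyl group of each ArO(Me)–BBr3 adduct), a reaction type known to tolerate 4-methoxybenzylidene stilbenoids and methoxybenzaldehydes, with a cold quench and quick extraction to take HBr away from the stilbene.

Step 10
Reactants: 16 seco-vitisinol B
Product: 17 vitisinol B
Conditions: TsOH·H2O (0.2 equiv), MeCN (5 mM), Ar, rt → 40 °C
Reagents that add atoms: none
Why: Reversible protonation of the exocyclic C5=Cα alkene at C5 gives a Cα cation that is an O-protonated p-quinone methide, and the C6 phenol of ring A adds to Cα with loss of a proton. The closest known reaction type is the acid-mediated cyclisation of 2-hydroxystilbenes to trans-2-aryl-2,3-dihydrobenzofurans used in stilbenoid oligomer chemistry. The furan (O6, C6, C5a, C5, Cα) closes in a 5-exo-trig mode onto the methide carbon. The new centre C5 (furan C3) should be controlled thermodynamically by the fixed C10/C11 centres because protonation is reversible, and furan C2 by C5, the aryl settling trans to ring B through reversible ring opening; that this equilibrium favours the natural diastereomer has to be verified. The step needs exclusive O-cyclisation, which geometry secures: only O6 is peri to Cα, and the aryl carbons within reach are meta to their hydroxyls and not nucleophilic. High dilution under argon should suppress intermolecular capture of the cation by resorcinol rings and condensation at the aldehyde.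

Compound list
1 | methyl 2-(3,5-dimethoxyphenyl)acetate | COC(=O)Cc1cc(OC)cc(OC)c1 | starting material
2 | 3,5-dimethoxybenzoyl chloride | COc1cc(cc(OC)c1)C(=O)Cl | starting material
3 | methyl 2-[2-(3,5-dimethoxybenzoyl)-3,5-dimethoxyphenyl]acetate | COC(=O)Cc1cc(OC)cc(OC)c1C(=O)c1cc(OC)cc(OC)c1 | intermediate
4 | 2-[2-(3,5-dimethoxybenzoyl)-3,5-dimethoxyphenyl]acetic acid | OC(=O)Cc1cc(OC)cc(OC)c1C(=O)c1cc(OC)cc(OC)c1 | intermediate
5 | 1,3,6,8-tetramethoxy-5H-dibenzo[a,d][7]annulene-5,11(10H)-dione | O=C1Cc2cc(OC)cc(OC)c2C(=O)c2cc(OC)cc(OC)c12 | intermediate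
6 | 4-bromo-2-iodoanisole | COc1ccc(Br)cc1I | starting material
7 | rac-10-(5-bromo-2-methoxyphenyl)-1,3,6,8-tetramethoxy-5H-dibenzo[a,d][7]annulene-5,11(10H)-dione (C10 configurationally labile) | COc1ccc(Br)cc1C1c2cc(OC)cc(OC)c2C(=O)c2cc(OC)cc(OC)c2C1=O | intermediate
8 | (10R,11S)-10-(5-bromo-2-methoxyphenyl)-11-hydroxy-1,3,6,8-tetramethoxy-10,11-dihydro-5H-dibenzo[a,d][7]annulen-5-one (aryl and OH cis) | COc1ccc(Br)cc1[C@H]1c2cc(OC)cc(OC)c2C(=O)c2cc(OC)cc(OC)c2[C@H]1O | intermediate
9 | anisole | COc1ccccc1 | starting material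
10 | (10R,11S)-10-(5-bromo-2-methoxyphenyl)-1,3,6,8-tetramethoxy-11-(4-methoxyphenyl)-10,11-dihydro-5H-dibenzo[a,d][7]annulen-5-one (aryls trans) | COc1ccc(Br)cc1[C@H]1c2cc(OC)cc(OC)c2C(=O)c2cc(OC)cc(OC)c2[C@@H]1c1ccc(OC)cc1 | intermediate
11 | 4-methoxybenzylmagnesium chloride (commercial THF solution) | COc1ccc(C[Mg]Cl)cc1 | starting material
12 | (10R,11S)-10-(5-bromo-2-methoxyphenyl)-5-(4-methoxybenzyl)-1,3,6,8-tetramethoxy-11-(4-methoxyphenyl)-10,11-dihydro-5H-dibenzo[a,d][7]annulen-5-ol (C5 epimer mixture) | COc1ccc(Br)cc1[C@H]1c2cc(OC)cc(OC)c2C(O)(Cc2ccc(OC)cc2)c2cc(OC)cc(OC)c2[C@@H]1c1ccc(OC)cc1 | intermediate (not isolated)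
13 | (10R,11S,E)-10-(5-bromo-2-methoxyphenyl)-5-(4-methoxybenzylidene)-1,3,6,8-tetramethoxy-11-(4-methoxyphenyl)-10,11-dihydro-5H-dibenzo[a,d][7]annulene | COc1ccc(Br)cc1[C@H]1c2cc(OC)cc(OC)c2/C(=C/c2ccc(OC)cc2)c2cc(OC)cc(OC)c2[C@@H]1c1ccc(OC)cc1 | intermediate
14 | aryllithium from 13 (Li in place of Br) | [Li]c1ccc(OC)c(c1)[C@H]1c2cc(OC)cc(OC)c2/C(=C/c2ccc(OC)cc2)c2cc(OC)cc(OC)c2[C@@H]1c1ccc(OC)cc1 | intermediate (not isolated)
15 | 4-methoxy-3-[(10R,11S,E)-1,3,6,8-tetramethoxy-5-(4-methoxybenzylidene)-11-(4-methoxyphenyl)-10,11-dihydro-5H-dibenzo[a,d][7]annulen-10-yl]benzaldehyde | O=Cc1ccc(OC)c(c1)[C@H]1c2cc(OC)cc(OC)c2/C(=C/c2ccc(OC)cc2)c2cc(OC)cc(OC)c2[C@@H]1c1ccc(OC)cc1 | intermediate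
16 | seco-vitisinol B, 4-hydroxy-3-[(10R,11S,E)-1,3,6,8-tetrahydroxy-5-(4-hydroxybenzylidene)-11-(4-hydroxyphenyl)-10,11-dihydro-5H-dibenzo[a,d][7]annulen-10-yl]benzaldehyde | O=Cc1ccc(O)c(c1)[C@H]1c2cc(O)cc(O)c2/C(=C/c2ccc(O)cc2)c2cc(O)cc(O)c2[C@@H]1c1ccc(O)cc1 | intermediate
17 | vitisinol B (C10 R, C11 S, aryls trans; dihydrofuran C2 S, C3 S, 2,3-trans) | O=Cc1ccc(O)c([C@H]2c3cc(O)cc4c3[C@H](c3cc(O)cc(O)c3[C@@H]2c2ccc(O)cc2)[C@@H](c2ccc(O)cc2)O4)c1 | target

Total steps: 10. Longest linear sequence: 10 steps (1 → 17).

Steps most likely to fail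

Step 10. The reversible protonation and ring closure may settle on a mixture or on the wrong C5 epimer, and the long-lived quinone-methide cation may be intercepted by another molecule. The fallback sets out from 13 and comes back at 17, and it places H5 kinetically instead of by equilibration. Hydroboration–oxidation of 13 (BH3·THF, then NaOH/H2O2) should add H to C5 and OH to Cα by syn addition from the less hindered face, giving the bromo carbinol F1 (drawn with the C5 configuration of 17; the facial preference has to be established, and the carbinol centre is irrelevant). Treatment with n-BuLi (2.2 equiv, the first equivalent forming the alkoxide) and then DMF should give the formyl carbinol F2. BBr3 (CH2Cl2, −78 → 0 °C) with aqueous quench should then cleave the seven methyl ethers and ionise the 4-oxygenated benzylic carbinol to the quinone methide, which the C6 phenol captures 5-exo to give 17 without passing through the alkene.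

Step 9. Boron Lewis acid and HBr may protonate the electron-rich stilbene while the phenols are being freed, so that cyclisation or oligomerisation starts outside the controlled conditions of step 10, and cleavage of seven ethers may stop short. The fallback sets out from 10 and comes back at 16, and it moves the ether cleavage to the robust ketone stage. BBr3 on 10 should give the hexaphenol ketone F3, and TBSCl/imidazole in DMF the hexasilyl ether F4. Addition of 4-(tert-butyldimethylsilyloxy)benzylmagnesium chloride F5 (from the benzyl chloride and Mg) should give the silylated tertiary carbinol F6, which catalytic PPTS in toluene dehydrates to the silylated bromo stilbene F7. n-BuLi/DMF as in step 8 should give the silylated aldehyde F8, and TBAF buffered with AcOH (THF, 0 °C) removes the seven silyl groups without acid to give 16.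

Step 5. Hydride transfer to the di-ortho-substituted α,α-diaryl ketone may be too slow, or the catalyst may discriminate the two interconverting C10 epimers poorly. The fallback sets out from 7 and comes back at 8, and it replaces catalyst control by resolution. NaBH4 (THF/MeOH, −20 °C) should reduce C11 anti to the C10 aryl under substrate control to give the racemic cis carbinol F9. Esterification with (S)-O-methylmandelic acid (DCC, DMAP) and chromatographic separation of the two diastereomers should give the (10R,11S) O-methylmandelate F10, from which LiOH (THF/H2O) releases 8.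

Further compounds
F1 | step 10 | (10R,11S)-10-(5-bromo-2-methoxyphenyl)-5-[hydroxy(4-methoxyphenyl)methyl]-1,3,6,8-tetramethoxy-11-(4-methoxyphenyl)-10,11-dihydro-5H-dibenzo[a,d][7]annulene (C5 as in 17, carbinol centre unspecified) | COc1ccc(Br)cc1[C@H]1c2cc(OC)cc(OC)c2[C@@H](C(O)c2ccc(OC)cc2)c2cc(OC)cc(OC)c2[C@@H]1c1ccc(OC)cc1
F2 | step 10 | formyl carbinol (CHO in place of Br in F1) | O=Cc1ccc(OC)c(c1)[C@H]1c2cc(OC)cc(OC)c2[C@@H](C(O)c2ccc(OC)cc2)c2cc(OC)cc(OC)c2[C@@H]1c1ccc(OC)cc1
F3 | step 9 | (10R,11S)-10-(5-bromo-2-hydroxyphenyl)-1,3,6,8-tetrahydroxy-11-(4-hydroxyphenyl)-10,11-dihydro-5H-dibenzo[a,d][7]annulen-5-one | Oc1ccc(Br)cc1[C@H]1c2cc(O)cc(O)c2C(=O)c2cc(O)cc(O)c2[C@@H]1c1ccc(O)cc1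
F4 | step 9 | hexakis(tert-butyldimethylsilyl) ether of F3 | CC(C)(C)[Si](C)(C)Oc1ccc(Br)cc1[C@H]1c2cc(O[Si](C)(C)C(C)(C)C)cc(O[Si](C)(C)C(C)(C)C)c2C(=O)c2cc(O[Si](C)(C)C(C)(C)C)cc(O[Si](C)(C)C(C)(C)C)c2[C@@H]1c1ccc(O[Si](C)(C)C(C)(C)C)cc1
F5 | step 9 | 4-(tert-butyldimethylsilyloxy)benzylmagnesium chloride | CC(C)(C)[Si](C)(C)Oc1ccc(C[Mg]Cl)cc1
F6 | step 9 | silylated C5 tertiary carbinol (C5 epimer mixture) | CC(C)(C)[Si](C)(C)Oc1ccc(Br)cc1[C@H]1c2cc(O[Si](C)(C)C(C)(C)C)cc(O[Si](C)(C)C(C)(C)C)c2C(O)(Cc2ccc(O[Si](C)(C)C(C)(C)C)cc2)c2cc(O[Si](C)(C)C(C)(C)C)cc(O[Si](C)(C)C(C)(C)C)c2[C@@H]1c1ccc(O[Si](C)(C)C(C)(C)C)cc1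
F7 | step 9 | heptakis(tert-butyldimethylsilyl) bromo benzylidene compound (silyl analogue of 13) | CC(C)(C)[Si](C)(C)Oc1ccc(Br)cc1[C@H]1c2cc(O[Si](C)(C)C(C)(C)C)cc(O[Si](C)(C)C(C)(C)C)c2/C(=C/c2ccc(O[Si](C)(C)C(C)(C)C)cc2)c2cc(O[Si](C)(C)C(C)(C)C)cc(O[Si](C)(C)C(C)(C)C)c2[C@@H]1c1ccc(O[Si](C)(C)C(C)(C)C)cc1
F8 | step 9 | heptakis(tert-butyldimethylsilyl) ether of 16 | O=Cc1ccc(O[Si](C)(C)C(C)(C)C)c(c1)[C@H]1c2cc(O[Si](C)(C)C(C)(C)C)cc(O[Si](C)(C)C(C)(C)C)c2/C(=C/c2ccc(O[Si](C)(C)C(C)(C)C)cc2)c2cc(O[Si](C)(C)C(C)(C)C)cc(O[Si](C)(C)C(C)(C)C)c2[C@@H]1c1ccc(O[Si](C)(C)C(C)(C)C)cc1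
F9 | step 5 | racemic cis carbinol (8 and its 10S,11R enantiomer) | COc1ccc(Br)cc1[C@H]1c2cc(OC)cc(OC)c2C(=O)c2cc(OC)cc(OC)c2[C@H]1O.COc1ccc(Br)cc1[C@@H]1c2cc(OC)cc(OC)c2C(=O)c2cc(OC)cc(OC)c2[C@@H]1O
F10 | step 5 | (S)-O-methylmandelate of 8 | COc1ccc(Br)cc1[C@H]1c2cc(OC)cc(OC)c2C(=O)c2cc(OC)cc(OC)c2[C@H]1OC(=O)[C@@H](OC)c1ccccc1
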